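**Retrosynthetic overview**

1. Target 17 ⇐ formylation of primary allylic alcohol 16 ⇐ lipase-selective deacetylation of triacetate 15.
2. Ring B, the (E)-tetrasubstituted alkylidene, C-4a and the allylic acetate at C-2 of 15 ⇐ dienyne 14 by an oxidative, divalent-palladium methylative carbocyclisation/1,4-acetoxylation (proposed new step).
3. Side chain of 14 ⇐ aldehyde 11 (asymmetric propargylation, hydroxymethylation) ⇐ nitro diene 9 (Nef); the diene of 9 ⇐ cyclohexenone 7 (enol triflate, reduction).
4. Key skeletal step: one-carbon ring expansion (1,2-alkenyl shift with loss of N2) of cyclopentenone 5 to the six-membered ketone 7; 5 ⇐ 4-alkynal 4 (Rh hydroacylation) ⇐ hex-4-ynal + (E)-1-nitropropene (organocatalytic Michael addition sets the centres that become C-8a and C-8).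
5. Ring order: five-membered precursor of ring A → ring expansion to six-membered ring A → ring B closed last.

Assumption: bicyclic compounds are named on the naphthalene skeleton (acetates at C-2 and C-7, alkylidene at C-5), and 1 and 3 are taken as catalogue chemicals.

**Route**

Step 1
Reactants: 1 hex-4-yn-1-ol
Product: 2 hex-4-ynal
Conditions: TEMPO (10 mol%), PhI(OAc)2 (1.1 equiv), CH2Cl2, 20 °C
Reagents that add atoms: none
Why: TEMPO/PhI(OAc)2 oxidation (oxoammonium-mediated alcohol oxidation) stops at the aldehyde and leaves the internal alkyne untouched.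

Step 2
Reactants: 2 hex-4-ynal (1.5 equiv); 3 (E)-1-nitroprop-1-ene
Product: 4 (2R,3R)-2-(but-2-yn-1-yl)-3-methyl-4-nitrobutanal
Conditions: (S)-α,α-diphenylprolinol trimethylsilyl ether (10 mol%), 4-nitrophenol (10 mol%), toluene, 0 °C
Reagents that add atoms: none
Why: Hayashi–Jørgensen enamine-catalysed Michael addition, in which the E-enamine, shielded on one face by the diarylsilyloxymethyl group, adds to the nitroalkene through the acyclic synclinal transition state to give the syn adduct and set both stereocentres (2R,3R, the future C-8a and C-8).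

Step 3
Reactants: 4 (2R,3R)-2-(but-2-yn-1-yl)-3-methyl-4-nitrobutanal
Product: 5 (5R)-2-methyl-5-[(2R)-1-nitropropan-2-yl]cyclopent-2-en-1-one
Conditions: [Rh(dppe)]2(BF4)2 (5 mol%), acetone, 25 °C
Reagents that add atoms: none
Why: Intramolecular trans-hydroacylation of a 4-alkynal by cationic monovalent rhodium (acyl–Rh–H addition across the alkyne with C–C bond formation at the distal, methyl-bearing alkyne carbon) gives the 2-methylcyclopentenone under neutral conditions that do not epimerise the α-stereocentre.

Step 4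
Reactants: 5 (5R)-2-methyl-5-[(2R)-1-nitropropan-2-yl]cyclopent-2-en-1-one
Product: 7 (6R)-3-methyl-6-[(2R)-1-nitropropan-2-yl]cyclohex-3-en-1-one, via 2-trimethylsilyl ketone 6 (not isolated)
Conditions: TMSCHN2 (1.2 equiv), BF3·OEt2 (1.1 equiv), CH2Cl2, −78 °C; then Bu4NF, AcOH, THF, −40 → 0 °C
Reagents that add atoms: (trimethylsilyl)diazomethane, C[Si](C)(C)C=[N+]=[N-]
Why: Lewis-acid-promoted diazoalkane homologation (Tiffeneau–Demjanov-type ring expansion), in which the diazo carbon adds to the BF3-bound carbonyl and the alkenyl carbon undergoes the 1,2-shift with loss of N2 to enlarge the five-membered ring to the six-membered ring A precursor, after which buffered fluoride removes silicon with kinetic α-protonation and the C-6 stereocentre is not touched.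

Step 5
Reactants: 7 (6R)-3-methyl-6-[(2R)-1-nitropropan-2-yl]cyclohex-3-en-1-one
Product: 8 (6R)-3-methyl-6-[(2R)-1-nitropropan-2-yl]cyclohexa-1,3-dien-1-yl trifluoromethanesulfonate
Conditions: Tf2O (1.2 equiv), 2,6-di-tert-butyl-4-methylpyridine (1.5 equiv), CH2Cl2, 0 °C
Reagents that add atoms: trifluoromethanesulfonic anhydride, O=S(=O)(OS(=O)(=O)C(F)(F)F)C(F)(F)F
Why: Enol triflate formation under non-basic conditions takes place at the doubly activated C-2 methylene to give the conjugated dienyl triflate, leaving the acidic nitromethyl group and the C-6 stereocentre alone.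

Step 6
Reactants: 8 (6R)-3-methyl-6-[(2R)-1-nitropropan-2-yl]cyclohexa-1,3-dien-1-yl trifluoromethanesulfonate
Product: 9 (5S)-2-methyl-5-[(2R)-1-nitropropan-2-yl]cyclohexa-1,3-diene
Conditions: Pd(OAc)2 (5 mol%), PPh3 (10 mol%), HCO2H, Bu3N, DMF, 60 °C
Reagents that add atoms: none
Why: Palladium-catalysed formate reduction of an alkenyl triflate (oxidative addition to zerovalent palladium, decarboxylation of formate to the hydride, reductive elimination) replaces OTf by H and gives the 1,3-diene of ring A without moving the double bonds.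

Step 7
Reactants: 9 (5S)-2-methyl-5-[(2R)-1-nitropropan-2-yl]cyclohexa-1,3-diene
Product: 11 (2R)-2-[(1S)-4-methylcyclohexa-2,4-dien-1-yl]propanal, via sodium nitronate 10 (not isolated)
Conditions: NaOMe (1.05 equiv), MeOH, 0 °C; then aq. TiCl3 (4 equiv), NH4OAc buffer, 0 → 20 °C
Reagents that add atoms: water, O
Why: Reductive Nef reaction (trivalent titanium reduces the nitronate to the imine, which hydrolyses) unmasks the aldehyde under buffered, non-oxidising conditions that spare the diene and the adjacent stereocentre.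

Step 8
Reactants: 11 (2R)-2-[(1S)-4-methylcyclohexa-2,4-dien-1-yl]propanal
Product: 12 (2R,3R)-2-[(1S)-4-methylcyclohexa-2,4-dien-1-yl]hex-5-yn-3-ol
Conditions: allenylboronic acid pinacol ester (1.5 equiv), (R)-TRIP [(R)-3,3′-bis(2,4,6-triisopropylphenyl)-1,1′-binaphthyl-2,2′-diyl hydrogen phosphate] (5 mol%), 4 Å MS, toluene, −20 °C
Reagents that add atoms: allenylboronic acid pinacol ester, CC1(C)OB(C=C=C)OC1(C)C
Why: Chiral-phosphoric-acid-catalysed propargylation (SE2′ allenylboration through a six-membered chair transition state) sets the carbinol centre (3R, the future C-7) under catalyst control, the (R)-acid being the enantiomer that gives R-configured homopropargylic alcohols and here matching the Felkin–Anh preference of the α-methyl aldehyde.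

Step 9
Reactants: 12 (2R,3R)-2-[(1S)-4-methylcyclohexa-2,4-dien-1-yl]hex-5-yn-3-ol
Product: 14 (5R,6R)-6-[(1S)-4-methylcyclohexa-2,4-dien-1-yl]hept-2-yne-1,5-diyl diacetate, via dilithium dialkoxide 13 (not isolated)
Conditions: n-BuLi (2.1 equiv), THF, −78 °C; CH2O (gas from cracked paraformaldehyde, 1.2 equiv), −78 → 0 °C; then Ac2O (3 equiv), DMAP (cat.), 0 → 20 °C
Reagents that add atoms: formaldehyde, C=O; acetic anhydride, CC(=O)OC(C)=O
Why: Acetylide addition to formaldehyde (alkyne hydroxymethylation) followed by acylation of both lithium alkoxides in the same flask installs the propargylic CH2O carbon and the two acetates without touching any stereocentre.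

Step 10
Reactants: 14 (5R,6R)-6-[(1S)-4-methylcyclohexa-2,4-dien-1-yl]hept-2-yne-1,5-diyl diacetate
Product: 15 (2R,4aS,7R,8R,8aS)-5-[(2E)-1-acetoxypropan-2-ylidene]-3,8-dimethyl-1,2,4a,5,6,7,8,8a-octahydronaphthalene-2,7-diyl diacetate
Conditions: Pd(OAc)2 (10 mol%), MeB(OH)2 (2 equiv), 1,4-benzoquinone (20 mol%), MnO2 (2 equiv), LiOAc (2 equiv), AcOH/acetone 1:4, 40 °C
Reagents that add atoms: methylboronic acid, CB(O)O; acetic acid, CC(=O)O
Why: Proposed new method: methylboronic acid transmetalates to divalent palladium (as in palladium-catalysed C–H methylation), MePd(OAc) adds syn across the diene-chelated alkyne (methyl to the distal carbon, palladium to the carbon that can reach the diene), the alkenyl–Pd bond inserts the proximal diene double bond on the tether face (cis ring fusion, sets C-4a, methyl ends cis to C-4a so the alkene is E), and the resulting η3-allyl complex passes acetate from palladium to the same face (benzoquinone-induced inner-sphere migration in the absence of chloride) to set the C-2 acetate cis to the new C–C bond, with zerovalent palladium reoxidised by benzoquinone/MnO2; the closest known reaction type is the divalent-palladium-catalysed intramolecular 1,4-oxidation of cyclic 1,3-dienes by an alkenylpalladium made through chloropalladation of a tethered alkyne, here started instead by methylpalladation from a boronic acid.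

Step 11
Reactants: 15 (2R,4aS,7R,8R,8aS)-5-[(2E)-1-acetoxypropan-2-ylidene]-3,8-dimethyl-1,2,4a,5,6,7,8,8a-octahydronaphthalene-2,7-diyl diacetate
Product: 16 (2R,4aS,7R,8R,8aS)-5-[(2E)-1-hydroxypropan-2-ylidene]-3,8-dimethyl-1,2,4a,5,6,7,8,8a-octahydronaphthalene-2,7-diyl diacetate
Conditions: immobilised Candida antarctica lipase B, n-BuOH (5 equiv), MTBE, 30 °C
Reagents that add atoms: none
Why: Lipase-catalysed transesterification is selective for the unhindered primary allylic acetate over the two secondary acetates, so only the side-chain ester is cleaved.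

Step 12
Reactants: 16 (2R,4aS,7R,8R,8aS)-5-[(2E)-1-hydroxypropan-2-ylidene]-3,8-dimethyl-1,2,4a,5,6,7,8,8a-octahydronaphthalene-2,7-diyl diacetate
Product: 17 (2E)-2-[(2R,4aS,7R,8R,8aS)-2,7-diacetoxy-3,8-dimethyl-1,2,6,7,8,8a-hexahydronaphthalen-5(4aH)-ylidene]propyl formate (CNP0262962.1)
Conditions: HCO2H (1.5 equiv), DCC (1.5 equiv), DMAP (5 mol%), CH2Cl2, 0 °C
Reagents that add atoms: formic acid, O=CO
Why: Steglich-type esterification (carbodiimide activation of formic acid) formylates the primary allylic alcohol under neutral conditions that leave the acetates, the skipped diene and the alkene geometry intact.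

**Compound list**

1 | hex-4-yn-1-ol | CC#CCCCO | starting material
2 | hex-4-ynal | CC#CCCC=O | intermediate
3 | (E)-1-nitroprop-1-ene | C/C=C/[N+](=O)[O-] | starting material
4 | (2R,3R)-2-(but-2-yn-1-yl)-3-methyl-4-nitrobutanal | CC#CC[C@@H](C=O)[C@@H](C)C[N+](=O)[O-] | intermediate
5 | (5R)-2-methyl-5-[(2R)-1-nitropropan-2-yl]cyclopent-2-en-1-one | CC1=CC[C@@H](C1=O)[C@@H](C)C[N+](=O)[O-] | intermediate
6 | (6R)-3-methyl-6-[(2R)-1-nitropropan-2-yl]-2-(trimethylsilyl)cyclohex-3-en-1-one (both C-2 epimers; not isolated) | CC1=CC[C@@H](C(=O)C1[Si](C)(C)C)[C@@H](C)C[N+](=O)[O-] | intermediate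
7 | (6R)-3-methyl-6-[(2R)-1-nitropropan-2-yl]cyclohex-3-en-1-one | CC1=CC[C@@H](C(=O)C1)[C@@H](C)C[N+](=O)[O-] | intermediate
8 | (6R)-3-methyl-6-[(2R)-1-nitropropan-2-yl]cyclohexa-1,3-dien-1-yl trifluoromethanesulfonate | CC1=CC[C@@H](C(OS(=O)(=O)C(F)(F)F)=C1)[C@@H](C)C[N+](=O)[O-] | intermediate
9 | (5S)-2-methyl-5-[(2R)-1-nitropropan-2-yl]cyclohexa-1,3-diene | CC1=CC[C@@H](C=C1)[C@@H](C)C[N+](=O)[O-] | intermediate
10 | sodium (2R)-2-[(1S)-4-methylcyclohexa-2,4-dien-1-yl]propane-1-nitronate (not isolated) | CC1=CC[C@@H](C=C1)[C@@H](C)C=[N+]([O-])[O-].[Na+] | intermediate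
11 | (2R)-2-[(1S)-4-methylcyclohexa-2,4-dien-1-yl]propanal | CC1=CC[C@@H](C=C1)[C@@H](C)C=O | intermediate
12 | (2R,3R)-2-[(1S)-4-methylcyclohexa-2,4-dien-1-yl]hex-5-yn-3-ol | CC1=CC[C@@H](C=C1)[C@@H](C)[C@H](O)CC#C | intermediate
13 | dilithium (5R,6R)-6-[(1S)-4-methylcyclohexa-2,4-dien-1-yl]hept-2-yne-1,5-diolate (not isolated) | CC1=CC[C@@H](C=C1)[C@@H](C)[C@H]([O-])CC#CC[O-].[Li+].[Li+] | intermediate
14 | (5R,6R)-6-[(1S)-4-methylcyclohexa-2,4-dien-1-yl]hept-2-yne-1,5-diyl diacetate | CC1=CC[C@@H](C=C1)[C@@H](C)[C@H](OC(C)=O)CC#CCOC(C)=O | intermediate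
15 | (2R,4aS,7R,8R,8aS)-5-[(2E)-1-acetoxypropan-2-ylidene]-3,8-dimethyl-1,2,4a,5,6,7,8,8a-octahydronaphthalene-2,7-diyl diacetate | CC(=O)O[C@@H]1C[C@@H]2[C@@H](C)[C@H](OC(C)=O)C/C(=C(/C)COC(C)=O)[C@@H]2C=C1C | intermediate
16 | (2R,4aS,7R,8R,8aS)-5-[(2E)-1-hydroxypropan-2-ylidene]-3,8-dimethyl-1,2,4a,5,6,7,8,8a-octahydronaphthalene-2,7-diyl diacetate | CC(=O)O[C@@H]1C[C@@H]2[C@@H](C)[C@H](OC(C)=O)C/C(=C(/C)CO)[C@@H]2C=C1C | intermediate
17 | (2E)-2-[(2R,4aS,7R,8R,8aS)-2,7-diacetoxy-3,8-dimethyl-1,2,6,7,8,8a-hexahydronaphthalen-5(4aH)-ylidene]propyl formate | CC(=O)O[C@@H]1C[C@@H]2[C@@H](C)[C@H](OC(C)=O)C/C(=C(/C)COC=O)[C@@H]2C=C1C | target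

**Step count and risks**

Total steps: 12. Longest linear sequence: 12 (the route is fully linear).

Step 10 (proposed new step). Risks are slow boron-to-palladium methyl transfer, trans-acetoxypalladation or wrong-way methylpalladation of the alkyne, direct diacetoxylation of the diene, and Diels–Alder addition of benzoquinone (hence catalytic quinone with MnO2). The fallback uses two established reaction types, sets out from 14 and returns at 15. Chloride-free 1,4-diacetoxylation of the diene (Pd(OAc)2, catalytic benzoquinone, MnO2, LiOAc, AcOH, 25 °C) places the external acetate at the unhindered diene terminus anti to palladium and the palladium-delivered acetate next to the side chain, giving (1R,4R,5R)-5-[(2R,3R)-3,7-diacetoxyhept-5-yn-2-yl]-2-methylcyclohex-2-ene-1,4-diyl diacetate F1. Treatment of F1 with Pd(PPh3)4, Me4Sn and LiCl in DMF at 60 °C then ionises the ring acetate next to the side chain with inversion; the allylpalladium adds syn across the tethered alkyne (palladium-ene type cyclisation; the allyl complex from the other acetate cannot cyclise and reverts), and the alkenylpalladium is methylated by Stille coupling to give 15.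

Step 4. Risks are competing migration of the saturated α′ carbon, double homologation, and reaction at the enone C=C. The regioisomeric enone must be removed, because after steps 5 and 6 it would lead to the diene with the opposite sense at the ring stereocentre. The fallback sets out from 5 and returns at 7. Addition of LiCHBr2 (CH2Br2, lithium 2,2,6,6-tetramethylpiperidide, THF, −78 °C, one extra equivalent for the nitroalkane) gives (5R)-1-(dibromomethyl)-2-methyl-5-[(2R)-1-nitropropan-2-yl]cyclopent-2-en-1-ol F2. n-BuLi (3 equiv, −78 °C) converts F2 into the β-oxido carbenoid, whose α-elimination with 1,2-alkenyl shift gives the ring-enlarged enolate; this is protonated with AcOH at −78 °C to give 7.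

Step 7. Risks are a low-yielding Nef reaction of a primary nitroalkane, epimerisation next to the new aldehyde, and acid sensitivity of the diene. The fallback sets out from 9 and returns at 11. NaNO2 and AcOH in DMSO at 35 °C convert the primary nitroalkane into (2R)-2-[(1S)-4-methylcyclohexa-2,4-dien-1-yl]propanoic acid F3 without loss of the α-centre. LiAlH4 in THF at 0 °C gives (2R)-2-[(1S)-4-methylcyclohexa-2,4-dien-1-yl]propan-1-ol F4, and TEMPO/PhI(OAc)2 oxidation gives 11.

Further compounds
F1 | step 10 | (1R,4R,5R)-5-[(2R,3R)-3,7-diacetoxyhept-5-yn-2-yl]-2-methylcyclohex-2-ene-1,4-diyl diacetate | CC(=O)O[C@@H]1C[C@H]([C@@H](C)[C@H](OC(C)=O)CC#CCOC(C)=O)[C@@H](OC(C)=O)C=C1C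
F2 | step 4 | (5R)-1-(dibromomethyl)-2-methyl-5-[(2R)-1-nitropropan-2-yl]cyclopent-2-en-1-ol (both C-1 epimers) | CC1=CC[C@@H](C1(O)C(Br)Br)[C@@H](C)C[N+](=O)[O-]
F3 | step 7 | (2R)-2-[(1S)-4-methylcyclohexa-2,4-dien-1-yl]propanoic acid | CC1=CC[C@@H](C=C1)[C@@H](C)C(=O)O
F4 | step 7 | (2R)-2-[(1S)-4-methylcyclohexa-2,4-dien-1-yl]propan-1-ol | CC1=CC[C@@H](C=C1)[C@@H](C)CO
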